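D, the ring, was what I had to count: its share of all the G that became D, X or E, in winter and in dawn.

| flask | G | remark | time |
|---|---|---|---|
| cedar | 0.29 M | run made earlier |  |
| alder | 1.7 M | run made earlier |  |
| winter | 2.0 M |  | 20 h |
| dawn | 0.46 M |  | 12 h |

| run | time / h | D / % | X / % | E / % |
|---|---|---|---|---|
| cedar | 0.833 | 3.6 | 13.4 | 0 |
| cedar | 2.00 | 7.4 | 23.5 | 0.2 |
| cedar | 4.00 | 12.3 | 31.8 | 0.4 |
| cedar | 6.00 | 16.3 | 34.6 | 1.9 |
| alder | 0.500 | 1.7 | 34.1 | 0.3 |
| alder | 1.00 | 2.7 | 48.2 | 0.4 |
| alder | 2.50 | 5.0 | 63.4 | 0.4 |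
| alder | 6.00 | 9.3 | 66.9 | 1.9 |

(scatter of a reading: 0.5 percentage points)

- a species is counted by the G in it: one X counts as two
- the numbers in the tables scatter by 0.5 percentage points (one standard deviation)

- the winner by share of D in all that became D or X or E; "neither" if no more than 2 percentage points parts them (winter / dawn / neither)
- share of D in all that became D or X or E, winter
- share of D in all that became D or X or E, dawn

I kept a ledger of the G charged, with g the fraction still free. In cedar, g read 83.0%, 68.9%, 55.5% and 47.2%, which gave an area under g of 3.92 h. E appeared after D, so I booked it as D gone on. D plus E at 6.00 h, over that area, read kD = 0.0464 h⁻¹, so I carried τ, the half-life of free G into D, at 14.9 h.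

The second entry was X. In alder it rose from 63.4% to 66.9% over the last interval, so I treated 2 G ⇌ X as a pre-equilibrium. With g at 21.9% in alder at 6.00 h, K, which is [X] over the square of [G], read 4.10 M⁻¹.

The books closed as g + a·g·g + kD·t·g = 1, with a = 2·K·c, c the charge, and the end g standing for the whole time. Winter had a = 16.4, so g = 19.5%. Dawn had the smaller a = 3.77, so g = 34.8%. With E counted in D, the shares came to 22.5% for winter and 29.8% for dawn, so I chose dawn.

The forecast stood higher in both, at 23% for winter and 33% for dawn, and also chose dawn: “Dilution favours D, so dawn wins.”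

The flasks gave 19.6% for winter and 30.7% for dawn, so the winner was dawn.

    D → E (k = 0.0320 h⁻¹)
    G → D (k = 0.0450 h⁻¹)
    2 G ⇌ X (K = 3.20 M⁻¹, k = 0.320 M⁻¹ h⁻¹)

In dawn at 12.0 h, 2 G ⇌ X by itself, both ways together, relaxed with a half-life of 2.34 h, shorter than the 15 h half-life of G into D. From 6.00 h to 12.0 h, dawn's G went from 40.6% to 33.4%; τ on the mean of these gives 10.3% of the charge, and D with E gained 9.79%. In winter, from 10.0 h to 20.0 h, the same count gives 9.54%, and D with E gained 9.24%.

All runs were generated by integration for substances that don't exist; scatter was added.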